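**Retrosynthetic overview**

- Feature: the benzene ring of the chromane is an orcinol ring with the ether oxygen O1 on C8a, OH on C7 and CH3 on C5. A 1,3-dioxygenated diene (C4a–C8a–C8–C7) and a but-2-ynoate (C5–C6) give exactly this pattern, while the quaternary C2 stays untouched in a pyran ring made from (R)-linalool.
- Target 27 ⇐ Still–Gennari Z-olefination of aldehyde 23 ⇐ E-allylic oxidation and two-carbon homologation of the prenyl terminus of chromanol 16 ⇐ decarboxylation of salicylate 14.
- 14 ⇐ Diels–Alder reaction and aromatisation of ketene-acetal diene 10 with methyl but-2-ynoate 11 (bonds C4a–C5 and C6–C7).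
- 10 ⇐ cyclic β-alkoxy enoate 9 ⇐ methyl acetoacetate dianion (from 6) + iodide 5 ⇐ (R)-linalool 1.
- Ring order: the pyran ring O1–C2–C3–C4–C4a–C8a first (step 5), the benzene ring second (step 7).

Key step: step 7

Assumption: commercial (R)-(−)-linalool of high enantiomeric purity supplies C2, so the enantiomeric purity of the target equals that of the linalool; chromane numbering (O1, C2 … C8a) is used throughout.

**Route**

Step 1
Reactants: 1 (R)-linalool
Product: 2 triethyl{[(3R)-3,7-dimethylocta-1,6-dien-3-yl]oxy}silane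
Conditions: Et3SiOTf, 2,6-lutidine, CH2Cl2, −78 → 0 °C
Reagents that add atoms: triethylsilyl trifluoromethanesulfonate, CC[Si](CC)(CC)OS(=O)(=O)C(F)(F)F
Why: O-silylation with a silyl triflate and a hindered pyridine base protects even a tertiary allylic alcohol at low temperature without ionisation, and since the C–O bond of the stereocentre is not broken the (R)-configuration of linalool is carried over.

Step 2
Reactants: 2 triethyl{[(3R)-3,7-dimethylocta-1,6-dien-3-yl]oxy}silane
Product: 4 (3R)-3,7-dimethyl-3-(triethylsilyloxy)oct-6-en-1-ol, via B-alkyl-9-borabicyclononane 3 (not isolated)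
Conditions: 9-BBN-H dimer, THF, 0 °C → rt; then aq. NaOH, 30% H2O2, 0 °C → rt
Reagents that add atoms: hydrogen peroxide, OO
Why: Hydroboration–oxidation, in which 9-BBN-H adds anti-Markovnikov to the monosubstituted vinyl group far faster than to the trisubstituted 6,7-alkene and alkaline peroxide then oxidises the C–B bond while the tertiary silyl ether survives.

Step 3
Reactants: 4 (3R)-3,7-dimethyl-3-(triethylsilyloxy)oct-6-en-1-ol
Product: 5 triethyl{[(3R)-1-iodo-3,7-dimethyloct-6-en-3-yl]oxy}silane
Conditions: I2, PPh3, imidazole, CH2Cl2, 0 °C → rt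
Reagents that add atoms: iodine, II
Why: Appel-type iodination (Garegg–Samuelsson conditions) converts the unhindered primary alcohol into the iodide by SN2 displacement of the alkoxyphosphonium ion in an imidazole-buffered medium that the silyl ether tolerates.

Step 4
Reactants: 5 triethyl{[(3R)-1-iodo-3,7-dimethyloct-6-en-3-yl]oxy}silane; 6 methyl acetoacetate
Product: 7 methyl (7S)-7,11-dimethyl-3-oxo-7-(triethylsilyloxy)dodec-10-enoate
Conditions: 6, NaH, THF, 0 °C; n-BuLi, 0 °C; then 5, 0 °C → rt; AcOH quench
Reagents that add atoms: none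
Why: Weiler dianion alkylation, in which the more basic γ-carbanion of the acetoacetate dianion displaces the primary iodide by SN2 to install C4a, C8a, C8 and C7 in one operation, the silyl ether preventing quenching of the dianion and oxetane formation (the descriptor changes to S only because the CIP ranking of the two chains changes).

Step 5
Reactants: 7 methyl (7S)-7,11-dimethyl-3-oxo-7-(triethylsilyloxy)dodec-10-enoate
Product: 9 methyl (2E)-2-[(6S)-6-methyl-6-(4-methylpent-3-en-1-yl)oxan-2-ylidene]acetate, via hydroxy keto ester 8 (not isolated)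
Conditions: TsOH·H2O (cat.), MeOH, 0 °C → rt; then toluene, PPTS (cat.), 4 Å MS, 70 °C
Reagents that add atoms: none
Why: Acid-catalysed methanolysis frees the tertiary alcohol, which closes onto the ketone by 6-exo-trig hemiketalisation, and the ketal then eliminates on heating to the conjugated exocyclic vinylogous carbonate (the cyclodehydration by which β-keto esters give 3-alkoxy-2-enoates), with the C2–O bond of the stereocentre never broken.

Step 6
Reactants: 9 methyl (2E)-2-[(6S)-6-methyl-6-(4-methylpent-3-en-1-yl)oxan-2-ylidene]acetate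
Product: 10 (2R)-6-[2-methoxy-2-(trimethylsilyloxy)ethenyl]-2-methyl-2-(4-methylpent-3-en-1-yl)-3,4-dihydro-2H-pyran
Conditions: LiN(i-Pr)2, THF, −78 °C; Me3SiCl, −78 °C → rt; pentane, filtration under Ar, used crude
Reagents that add atoms: chlorotrimethylsilane, C[Si](C)(C)Cl
Why: Vinylogous enolisation and O-silylation, in which the amide base removes the γ-hydrogen on the ring CH2 next to the enol ether carbon and the dienolate is trapped on oxygen as the methyl trimethylsilyl ketene acetal, as in the preparation of Brassard-type dienes from 3-methoxybut-2-enoates; any double-bond isomer of 9 converges on the same dienolate.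

Step 7
Reactants: 10 (2R)-6-[2-methoxy-2-(trimethylsilyloxy)ethenyl]-2-methyl-2-(4-methylpent-3-en-1-yl)-3,4-dihydro-2H-pyran; 11 methyl but-2-ynoate
Product: 14 methyl (2R)-7-hydroxy-2,5-dimethyl-2-(4-methylpent-3-en-1-yl)chromane-6-carboxylate, via silyl ketal cycloadduct 12 (not isolated), via cyclohexadienone 13 (not isolated)
Conditions: 11 (3 equiv), toluene, 110 °C, sealed tube; then 1 M aq. HCl, THF, rt
Reagents that add atoms: none
Why: A concerted, asynchronous [4+2] cycloaddition (Diels–Alder) in which the vinylogous ketene acetal is the 4π component: its γ-terminus C4a bonds to the β-carbon of the ynoate (C5, bearing CH3) and the acetal carbon C7 bonds to the α-carbon (C6, bearing CO2Me), giving the 1,4-cyclohexadiene 12. The closest known reaction type is the Diels–Alder reaction of 1-alkoxy-1-silyloxy-3-alkoxybuta-1,3-dienes (Brassard- and Danishefsky-type dienes) with acetylenic esters, which gives resorcylate esters after aromatisation. The benzene ring is closed by this intermolecular cycloaddition as a six-membered carbocycle fused along C4a–C8a to the existing dihydropyran; dilute acid then cleaves the O–Si bond of the silyl methyl ketal, methanol is expelled to give dienone 13, and tautomerisation of H-4a gives the phenol. No stereocentre remains in the new ring because C4a becomes aromatic, and C2 is not at risk because C8a stays trigonal and the O1–C2 bond is never broken. The selectivity needed is regiochemical, and it is secured by the three oxygen donors of the diene (O1 on C8a, OMe and OSiMe3 on C7), which make C4a the nucleophilic terminus and pair it with the electrophilic β-carbon of the ynoate; C4 is an outward substituent on the diene terminus, so the s-cis conformation is accessible.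

Step 8
Reactants: 14 methyl (2R)-7-hydroxy-2,5-dimethyl-2-(4-methylpent-3-en-1-yl)chromane-6-carboxylate
Product: 16 (2R)-2,5-dimethyl-2-(4-methylpent-3-en-1-yl)chroman-7-ol, via chromane-6-carboxylic acid 15 (not isolated)
Conditions: KOH, DMSO/H2O, 110 °C; then AcOH to pH 5, 110 °C
Reagents that add atoms: none
Why: Saponification of the hindered ortho-hydroxy ester followed by protodecarboxylation, which is easy for a 2-hydroxy-4-alkoxybenzoic acid because the electron-rich ipso carbon C6 is readily protonated and then loses CO2.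

Step 9
Reactants: 16 (2R)-2,5-dimethyl-2-(4-methylpent-3-en-1-yl)chroman-7-ol
Product: 17 {[(2R)-2,5-dimethyl-2-(4-methylpent-3-en-1-yl)chroman-7-yl]oxy}tri(propan-2-yl)silane
Conditions: i-Pr3SiCl, imidazole, DMF, rt
Reagents that add atoms: chlorotri(propan-2-yl)silane, CC(C)[Si](Cl)(C(C)C)C(C)C
Why: Silylation of the phenol masks it for the oxidation and the strongly basic steps that follow, and the bulky aryl triisopropylsilyl ether resists carbanions and hydride at low temperature.

Step 10
Reactants: 17 {[(2R)-2,5-dimethyl-2-(4-methylpent-3-en-1-yl)chroman-7-yl]oxy}tri(propan-2-yl)silane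
Product: 18 (2E)-5-[(2R)-2,5-dimethyl-7-(triisopropylsilyloxy)chroman-2-yl]-2-methylpent-2-en-1-ol
Conditions: SeO2 (cat.), t-BuOOH, CH2Cl2, 0 °C → rt, stopped before the enal builds up
Reagents that add atoms: tert-butyl hydroperoxide, CC(C)(C)OO (terminal oxidant); selenium dioxide, O=[Se]=O (oxygen carrier)
Why: Riley allylic oxidation under catalytic conditions (ene reaction, then [2,3]-sigmatropic shift) oxidises the (E)-methyl of the terminal trisubstituted alkene selectively, so the CH2OH ends up trans to the chain as the 6E-alkene of the target requires.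

Step 11
Reactants: 18 (2E)-5-[(2R)-2,5-dimethyl-7-(triisopropylsilyloxy)chroman-2-yl]-2-methylpent-2-en-1-ol
Product: 19 {[(2R)-2-[(3E)-5-bromo-4-methylpent-3-en-1-yl]-2,5-dimethylchroman-7-yl]oxy}tri(propan-2-yl)silane
Conditions: CBr4, PPh3, CH2Cl2, 0 °C
Reagents that add atoms: carbon tetrabromide, BrC(Br)(Br)Br
Why: Appel bromination converts the primary allylic alcohol into the bromide under neutral conditions, preserving the E-geometry and leaving the aryl silyl ether untouched.

Step 12
Reactants: 19 {[(2R)-2-[(3E)-5-bromo-4-methylpent-3-en-1-yl]-2,5-dimethylchroman-7-yl]oxy}tri(propan-2-yl)silane; 20 acetonitrile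
Product: 21 (4E)-7-[(2R)-2,5-dimethyl-7-(triisopropylsilyloxy)chroman-2-yl]-4-methylhept-4-enenitrile
Conditions: 20 (excess), n-BuLi, THF, −78 °C; then 19, −78 → −20 °C
Reagents that add atoms: none
Why: SN2 alkylation of lithiated acetonitrile at the unhindered CH2 terminus of the primary allylic bromide adds the two carbons that become C4 and C3 of the dienoate chain, an excess of the anion suppressing dialkylation.

Step 13
Reactants: 21 (4E)-7-[(2R)-2,5-dimethyl-7-(triisopropylsilyloxy)chroman-2-yl]-4-methylhept-4-enenitrile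
Product: 23 (4E)-7-[(2R)-2,5-dimethyl-7-(triisopropylsilyloxy)chroman-2-yl]-4-methylhept-4-enal, via N-aluminio aldimine 22 (not isolated)
Conditions: i-Bu2AlH, CH2Cl2, −78 °C; then 1 M aq. tartaric acid, 0 °C → rt
Reagents that add atoms: water, O
Why: Partial reduction of a nitrile, in which a single hydride adds to give the N-aluminio aldimine that is stable at low temperature and hydrolyses to the aldehyde on mild acidic work-up, the aryl silyl ether and the alkene being inert.

Step 14
Reactants: 24 methyl 2-[bis(2,2,2-trifluoroethoxy)phosphoryl]acetate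
Product: 25 methyl 2-[bis(2,2,2-trifluoroethoxy)phosphoryl]propanoate (racemic)
Conditions: t-BuOK, THF, 0 °C; MeI, 0 °C → rt
Reagents that add atoms: iodomethane, CI
Why: C-methylation of the stabilised phosphonate carbanion (enolate alkylation), with one equivalent each of base and electrophile to limit dimethylation.

Step 15
Reactants: 23 (4E)-7-[(2R)-2,5-dimethyl-7-(triisopropylsilyloxy)chroman-2-yl]-4-methylhept-4-enal; 25 methyl 2-[bis(2,2,2-trifluoroethoxy)phosphoryl]propanoate
Product: 26 methyl (2Z,6E)-9-[(2R)-2,5-dimethyl-7-(triisopropylsilyloxy)chroman-2-yl]-2,6-dimethylnona-2,6-dienoate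
Conditions: 25, KN(SiMe3)2, 18-crown-6, THF, −78 °C; then 23, −78 °C
Reagents that add atoms: none
Why: Still–Gennari modification of the Horner–Wadsworth–Emmons reaction, in which the electron-poor bis(trifluoroethyl) phosphonate with a dissociated potassium counter-ion eliminates rapidly from the kinetically formed adduct and so should give the (Z)-trisubstituted enoate.

Step 16
Reactants: 26 methyl (2Z,6E)-9-[(2R)-2,5-dimethyl-7-(triisopropylsilyloxy)chroman-2-yl]-2,6-dimethylnona-2,6-dienoate
Product: 27 methyl (2Z,6E)-9-[(2R)-7-hydroxy-2,5-dimethylchroman-2-yl]-2,6-dimethylnona-2,6-dienoate (CNP0319148.1)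
Conditions: Bu4NF, AcOH, THF, 0 °C
Reagents that add atoms: none
Why: Fluoride-mediated cleavage of the aryl silyl ether, buffered with acetic acid so that the medium does not become basic enough to isomerise or hydrolyse the Z-enoate.

**Compound list**

1 | (R)-linalool, (3R)-3,7-dimethylocta-1,6-dien-3-ol | C=C[C@](C)(O)CCC=C(C)C | starting material
2 | triethyl{[(3R)-3,7-dimethylocta-1,6-dien-3-yl]oxy}silane | C=C[C@](C)(O[Si](CC)(CC)CC)CCC=C(C)C | intermediate
3 | 9-[(3S)-3,7-dimethyl-3-(triethylsilyloxy)oct-6-en-1-yl]-9-borabicyclo[3.3.1]nonane | C1CC2CCCC(C1)B2CC[C@](C)(O[Si](CC)(CC)CC)CCC=C(C)C | intermediate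
4 | (3R)-3,7-dimethyl-3-(triethylsilyloxy)oct-6-en-1-ol | OCC[C@](C)(O[Si](CC)(CC)CC)CCC=C(C)C | intermediate
5 | triethyl{[(3R)-1-iodo-3,7-dimethyloct-6-en-3-yl]oxy}silane | ICC[C@](C)(O[Si](CC)(CC)CC)CCC=C(C)C | intermediate
6 | methyl acetoacetate | COC(=O)CC(C)=O | starting material
7 | methyl (7S)-7,11-dimethyl-3-oxo-7-(triethylsilyloxy)dodec-10-enoate | COC(=O)CC(=O)CCC[C@](C)(O[Si](CC)(CC)CC)CCC=C(C)C | intermediate
8 | methyl (7S)-7-hydroxy-7,11-dimethyl-3-oxododec-10-enoate (open form, in equilibrium with its cyclic hemiketal) | COC(=O)CC(=O)CCC[C@](C)(O)CCC=C(C)C | intermediate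
9 | methyl (2E)-2-[(6S)-6-methyl-6-(4-methylpent-3-en-1-yl)oxan-2-ylidene]acetate | COC(=O)/C=C1\CCC[C@@](C)(CCC=C(C)C)O1 | intermediate
10 | (2R)-6-[2-methoxy-2-(trimethylsilyloxy)ethenyl]-2-methyl-2-(4-methylpent-3-en-1-yl)-3,4-dihydro-2H-pyran | COC(O[Si](C)(C)C)=CC1=CCC[C@@](C)(CCC=C(C)C)O1 | intermediate
11 | methyl but-2-ynoate | CC#CC(=O)OC | starting material
12 | methyl (2R)-7-methoxy-2,5-dimethyl-2-(4-methylpent-3-en-1-yl)-7-(trimethylsilyloxy)-3,4,4a,7-tetrahydro-2H-chromene-6-carboxylate (C4a and C7 unassigned) | COC(=O)C1=C(C)C2CC[C@@](C)(CCC=C(C)C)OC2=CC1(OC)O[Si](C)(C)C | intermediate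
13 | methyl (2R)-2,5-dimethyl-2-(4-methylpent-3-en-1-yl)-7-oxo-3,4,4a,7-tetrahydro-2H-chromene-6-carboxylate (C4a unassigned) | COC(=O)C1=C(C)C2CC[C@@](C)(CCC=C(C)C)OC2=CC1=O | intermediate
14 | methyl (2R)-7-hydroxy-2,5-dimethyl-2-(4-methylpent-3-en-1-yl)chromane-6-carboxylate | COC(=O)c1c(O)cc2O[C@](C)(CCC=C(C)C)CCc2c1C | intermediate
15 | (2R)-7-hydroxy-2,5-dimethyl-2-(4-methylpent-3-en-1-yl)chromane-6-carboxylic acid | OC(=O)c1c(O)cc2O[C@](C)(CCC=C(C)C)CCc2c1C | intermediate
16 | (2R)-2,5-dimethyl-2-(4-methylpent-3-en-1-yl)chroman-7-ol | Cc1cc(O)cc2O[C@](C)(CCC=C(C)C)CCc12 | intermediate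
17 | {[(2R)-2,5-dimethyl-2-(4-methylpent-3-en-1-yl)chroman-7-yl]oxy}tri(propan-2-yl)silane | Cc1cc(O[Si](C(C)C)(C(C)C)C(C)C)cc2O[C@](C)(CCC=C(C)C)CCc12 | intermediate
18 | (2E)-5-[(2R)-2,5-dimethyl-7-(triisopropylsilyloxy)chroman-2-yl]-2-methylpent-2-en-1-ol | Cc1cc(O[Si](C(C)C)(C(C)C)C(C)C)cc2O[C@](C)(CC/C=C(\C)CO)CCc12 | intermediate
19 | {[(2R)-2-[(3E)-5-bromo-4-methylpent-3-en-1-yl]-2,5-dimethylchroman-7-yl]oxy}tri(propan-2-yl)silane | Cc1cc(O[Si](C(C)C)(C(C)C)C(C)C)cc2O[C@](C)(CC/C=C(\C)CBr)CCc12 | intermediate
20 | acetonitrile | CC#N | starting material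
21 | (4E)-7-[(2R)-2,5-dimethyl-7-(triisopropylsilyloxy)chroman-2-yl]-4-methylhept-4-enenitrile | Cc1cc(O[Si](C(C)C)(C(C)C)C(C)C)cc2O[C@](C)(CC/C=C(\C)CCC#N)CCc12 | intermediate
22 | N-(diisobutylaluminio) aldimine of aldehyde 23 | Cc1cc(O[Si](C(C)C)(C(C)C)C(C)C)cc2O[C@](C)(CC/C=C(\C)CCC=N[Al](CC(C)C)CC(C)C)CCc12 | intermediate
23 | (4E)-7-[(2R)-2,5-dimethyl-7-(triisopropylsilyloxy)chroman-2-yl]-4-methylhept-4-enal | Cc1cc(O[Si](C(C)C)(C(C)C)C(C)C)cc2O[C@](C)(CC/C=C(\C)CCC=O)CCc12 | intermediate
24 | methyl 2-[bis(2,2,2-trifluoroethoxy)phosphoryl]acetate | COC(=O)CP(=O)(OCC(F)(F)F)OCC(F)(F)F | starting material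
25 | methyl 2-[bis(2,2,2-trifluoroethoxy)phosphoryl]propanoate (racemic) | COC(=O)C(C)P(=O)(OCC(F)(F)F)OCC(F)(F)F | intermediate
26 | methyl (2Z,6E)-9-[(2R)-2,5-dimethyl-7-(triisopropylsilyloxy)chroman-2-yl]-2,6-dimethylnona-2,6-dienoate | COC(=O)/C(C)=C\CC/C(C)=C/CC[C@]1(C)CCc2c(C)cc(O[Si](C(C)C)(C(C)C)C(C)C)cc2O1 | intermediate
27 | methyl (2Z,6E)-9-[(2R)-7-hydroxy-2,5-dimethylchroman-2-yl]-2,6-dimethylnona-2,6-dienoate | COC(=O)/C(C)=C\CC/C(C)=C/CC[C@]1(C)CCc2c(C)cc(O)cc2O1 | target

**Step count and risks**

Total: 16 steps. Longest linear sequence: 15 steps (steps 1–13, 15 and 16, from (R)-linalool); step 14 is a one-step side branch.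

Steps most likely to fail:

1. Step 7. The β-methyl ynoate is a weak dienophile, so thermal decomposition or adventitious hydrolysis of the silyl ketene acetal may outrun the cycloaddition. The fallback sets out from 10 and replaces the alkyne by the more electrophilic allene ethyl buta-2,3-dienoate (toluene, 60–80 °C). Cycloaddition across its conjugated C2=C3 bond, with C4a again bonding to the central β-carbon, should give the 5-methylidene silyl ketal cycloadduct F1. Dilute-acid work-up (loss of the ketal substituents, then migration of the exocyclic double bond into the ring) should give ethyl (2R)-7-hydroxy-2,5-dimethyl-2-(4-methylpent-3-en-1-yl)chromane-6-carboxylate F2. Hydrolysis and decarboxylation under the conditions of step 8 bring the material back to the route at 16.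

2. Step 10. The allylic oxidation may stall at low conversion, run on to the enal, or attack the benzylic C4 position. The fallback sets out from 17 and cleaves the trisubstituted alkene (K2OsO4·2H2O cat., NaIO4, 2,6-lutidine, dioxane/H2O) to 3-[(2S)-2,5-dimethyl-7-(triisopropylsilyloxy)chroman-2-yl]propanal F3 (same spatial arrangement at C2; the descriptor changes by CIP ranking only). A Wittig reaction with the stabilised ylide ethyl 2-(triphenylphosphoranylidene)propanoate (toluene, 80 °C) rebuilds the E-alkene as ethyl (2E)-5-[(2R)-2,5-dimethyl-7-(triisopropylsilyloxy)chroman-2-yl]-2-methylpent-2-enoate F4. Reduction with i-Bu2AlH (CH2Cl2, −78 °C) rejoins the route at 18.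

3. Step 5. Under acid the elimination may stop at the ketal stage, or the trisubstituted alkene and the tertiary carbinol may undergo acid-promoted cyclisation or ionisation before the ring closes. The fallback sets out from 7 and removes the silyl group with buffered fluoride (Bu4NF, AcOH, THF) to give the lactol methyl 2-[(6S)-2-hydroxy-6-methyl-6-(4-methylpent-3-en-1-yl)oxan-2-yl]acetate F5. Dehydration under basic conditions through the anomeric trifluoroacetate ((CF3CO)2O, pyridine, CH2Cl2, 0 °C → rt), an elimination known for hemiketals bearing a CH2CO2R group, rejoins the route at 9.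

**Further compounds**

F1 | step 7 | ethyl (2R)-7-methoxy-2-methyl-5-methylidene-2-(4-methylpent-3-en-1-yl)-7-(trimethylsilyloxy)-3,4,4a,5,6,7-hexahydro-2H-chromene-6-carboxylate (C4a, C6 and C7 unassigned) | CCOC(=O)C1C(=C)C2CC[C@@](C)(CCC=C(C)C)OC2=CC1(OC)O[Si](C)(C)C
F2 | step 7 | ethyl (2R)-7-hydroxy-2,5-dimethyl-2-(4-methylpent-3-en-1-yl)chromane-6-carboxylate | CCOC(=O)c1c(O)cc2O[C@](C)(CCC=C(C)C)CCc2c1C
F3 | step 10 | 3-[(2S)-2,5-dimethyl-7-(triisopropylsilyloxy)chroman-2-yl]propanal | Cc1cc(O[Si](C(C)C)(C(C)C)C(C)C)cc2O[C@](C)(CCC=O)CCc12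
F4 | step 10 | ethyl (2E)-5-[(2R)-2,5-dimethyl-7-(triisopropylsilyloxy)chroman-2-yl]-2-methylpent-2-enoate | Cc1cc(O[Si](C(C)C)(C(C)C)C(C)C)cc2O[C@](C)(CC/C=C(\C)C(=O)OCC)CCc12
F5 | step 5 | methyl 2-[(6S)-2-hydroxy-6-methyl-6-(4-methylpent-3-en-1-yl)oxan-2-yl]acetate (anomeric mixture) | COC(=O)CC1(O)CCC[C@@](C)(CCC=C(C)C)O1
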